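**Retrosynthetic overview** (ring atoms numbered as in the target: C1 = C(OH)(chain), C2=C3, C4‑OH, C5‑OH, C6H2)
1. Target 20 ⇐ tris‑silyl ether 19 ⇐ enol triflate 18 (C2 oxygen removed, C2=C3 fixed) ⇐ α‑silyloxy ketone 17.
2. 17 ⇐ one‑flask 5→6 ring expansion of the C2‑symmetric cyclopentanone 14: the diazo carbon of 10, which already carries the C17 chain and a silyl group, is inserted by a 1,2‑shift and becomes C1; silyl shift and Rubottom oxidation then put oxygen on C1. This is the only ring‑forming event.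
3. 14 ⇐ (R)‑4‑silyloxycyclopentenone 11 by trans conjugate borylation/oxidation and silylation (sets C4/C5).
4. 10 ⇐ TMSCHN2 + bromide 9; 9 ⇐ B‑alkyl Suzuki coupling of 11‑bromoundec‑1‑ene 4 (from 1 + 2) with (E)‑1‑iodohexene 7 (from hexyne 5).

Assumption: 11 is bought as the TBS ether (R enantiomer); all other starting materials are stock chemicals.

**Step 1**
Reactants: 1 5-bromopent-1-ene; 2 1,6-dibromohexane
Product: 4 11-bromoundec-1-ene, via pent-4-en-1-ylmagnesium bromide 3 (not isolated)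
Conditions: 1, Mg, THF, 40 °C; then 2 (3 equiv), Li2CuCl4 (2 mol %), THF, −10 → 0 °C
Reagents that add atoms: none
Why: Kochi Cu‑catalysed sp3–sp3 Grignard coupling; the excess of dibromide holds it at mono‑coupling and no stereocentre is involved.

**Step 2**
Reactants: 5 hex-1-yne
Product: 7 (E)-1-iodohex-1-ene, via chloro[(E)-hex-1-en-1-yl]zirconocene 6 (not isolated)
Conditions: Cp2Zr(H)Cl, CH2Cl2, rt; then I2, 0 °C
Reagents that add atoms: iodine, II
Why: Schwartz hydrozirconation is a syn, anti‑Markovnikov addition and iodinolysis of C–Zr goes with retention, so the E geometry of the chain double bond is fixed here.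

**Step 3**
Reactants: 4 11-bromoundec-1-ene; 7 (E)-1-iodohex-1-ene
Product: 9 (5E)-17-bromoheptadec-5-ene, via B-(11-bromoundecyl)-9-BBN 8 (not isolated)
Conditions: 4, 9‑BBN, THF, 0 °C → rt; then 7, PdCl2(dppf) (3 mol %), aq K3PO4, THF–DMF, rt
Reagents that add atoms: none
Why: anti‑Markovnikov hydroboration followed by B‑alkyl Suzuki–Miyaura coupling, which keeps the E geometry of the alkenyl iodide and leaves the primary bromide untouched at rt.

**Step 4**
Reactants: 9 (5E)-17-bromoheptadec-5-ene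
Product: 10 [(13E)-1-diazooctadec-13-en-1-yl]trimethylsilane
Conditions: TMSCHN2, n‑BuLi, THF, −78 °C; then 9, −78 → 0 °C
Reagents that add atoms: (trimethylsilyl)diazomethane, C[Si](C)(C)C=[N+]=[N-]
Why: SN2 C‑alkylation of lithiated trimethylsilyldiazomethane by a primary bromide, a known entry to α‑silyl diazoalkanes; the diazo carbon is the future ring carbon C1.

**Step 5**
Reactants: 11 (4R)-4-(tert-butyldimethylsilyloxy)cyclopent-2-en-1-one
Product: 13 (3R,4R)-4-(tert-butyldimethylsilyloxy)-3-hydroxycyclopentan-1-one, via beta-boryl ketone 12 (not isolated)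
Conditions: B2pin2, CuCl (3 mol %), Xantphos, NaOt‑Bu (cat.), MeOH, THF, 0 °C; then NaBO3·4H2O, THF–H2O, 0 °C
Reagents that add atoms: sodium perborate, [Na+].[O-]B1OO1
Why: Cu‑catalysed conjugate borylation delivers boron anti to the 4‑silyloxy group and the C–B oxidation proceeds with retention, giving the trans (R,R) diol monoether.

**Step 6**
Reactants: 13 (3R,4R)-4-(tert-butyldimethylsilyloxy)-3-hydroxycyclopentan-1-one
Product: 14 (3R,4R)-3,4-bis(tert-butyldimethylsilyloxy)cyclopentan-1-one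
Conditions: TBSOTf, 2,6‑lutidine, CH2Cl2, −78 °C
Reagents that add atoms: tert-butyldimethylsilyl triflate, CC(C)(C)[Si](C)(C)OS(=O)(=O)C(F)(F)F
Why: low‑temperature silylation with a hindered base avoids β‑elimination and gives a C2‑symmetric ketone whose two α‑carbons are equivalent, so the ring expansion has no regiochemical issue.

**Step 7**
Reactants: 14 (3R,4R)-3,4-bis(tert-butyldimethylsilyloxy)cyclopentan-1-one; 10 [(13E)-1-diazooctadec-13-en-1-yl]trimethylsilane
Product: 17 (2R,4R,5R)-4,5-bis(tert-butyldimethylsilyloxy)-2-[(12E)-heptadec-12-en-1-yl]-2-(trimethylsilyloxy)cyclohexan-1-one, via alpha-silyl ketone 15 (not isolated), via enol silane 16 (not isolated)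
Conditions: 10 (1.3 equiv), Sc(OTf)3 (10 mol %), toluene, −40 → 23 °C, then 40 °C; then NaHCO3, mCPBA (1.05 equiv), CH2Cl2, −40 °C
Reagents that add atoms: meta-chloroperbenzoic acid, OOC(=O)c1cccc(Cl)c1
Why: Proposed new method: the diazo carbon of the 1‑alkyl‑1‑silyl diazomethane adds to the Sc‑activated ketone and a ring CH2 migrates with loss of N2 (Tiffeneau–Demjanov‑type 1,2‑shift, 5→6 ring expansion) to give 15, whose 1,3 C→O silyl shift gives the single tetrasubstituted enol silane 16 and blocks a second insertion; mCPBA then transfers oxygen to the nucleophilic chain‑bearing carbon C1 by axial attack on the half‑chair with both OTBS groups equatorial, anti to the OTBS on C5 (1,3 to C1), and silyl migration gives 17 with the new C1–O trans to the C5 oxygen and cis to the C4 oxygen; the closest known reactions are the Sc‑catalysed homologation of cycloalkanones with TMSCHN2 or disubstituted diazoalkanes and the Rubottom oxidation, neither shown so far with an α‑alkyl‑α‑silyl diazoalkane or as one sequence.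

**Step 8**
Reactants: 17 (2R,4R,5R)-4,5-bis(tert-butyldimethylsilyloxy)-2-[(12E)-heptadec-12-en-1-yl]-2-(trimethylsilyloxy)cyclohexan-1-one
Product: 18 (3R,4R,6R)-3,4-bis(tert-butyldimethylsilyloxy)-6-[(12E)-heptadec-12-en-1-yl]-6-(trimethylsilyloxy)cyclohex-1-en-1-yl trifluoromethanesulfonate
Conditions: KHMDS, THF, −78 °C; then PhNTf2, −78 → −20 °C
Reagents that add atoms: N-phenylbis(trifluoromethanesulfonimide), O=S(=O)(N(c1ccccc1)S(=O)(=O)C(F)(F)F)C(F)(F)F
Why: kinetic enolate O‑triflation; the ketone can enolise only towards C3 because C1 is quaternary, so the triflate marks the future C2=C3 bond, and trapping at −78 °C precedes β‑silyloxy elimination.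

**Step 9**
Reactants: 18 (3R,4R,6R)-3,4-bis(tert-butyldimethylsilyloxy)-6-[(12E)-heptadec-12-en-1-yl]-6-(trimethylsilyloxy)cyclohex-1-en-1-yl trifluoromethanesulfonate
Product: 19 (3R,4R,6R)-3,4-bis(tert-butyldimethylsilyloxy)-6-[(12E)-heptadec-12-en-1-yl]-6-(trimethylsilyloxy)cyclohex-1-ene
Conditions: Pd(OAc)2 (5 mol %), PPh3, n‑Bu3N, HCO2H, DMF, 60 °C
Reagents that add atoms: none
Why: Pd‑catalysed formate reduction of an enol triflate (oxidative addition, formate to hydride with loss of CO2, reductive elimination) replaces OTf by H without touching the isolated alkene or any stereocentre.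

**Step 10**
Reactants: 19 (3R,4R,6R)-3,4-bis(tert-butyldimethylsilyloxy)-6-[(12E)-heptadec-12-en-1-yl]-6-(trimethylsilyloxy)cyclohex-1-ene
Product: 20 (1R,4R,5R)-1-[(12E)-heptadec-12-en-1-yl]cyclohex-2-ene-1,4,5-triol
Conditions: TBAF (5 equiv), THF, 0 °C → rt
Reagents that add atoms: none
Why: fluoride‑mediated cleavage of the TMS and both TBS ethers under non‑acidic conditions that spare the allylic alcohols; no stereocentre is touched.

**Compound list**
1 | 5-bromopent-1-ene | C=CCCCBr | starting material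
2 | 1,6-dibromohexane | BrCCCCCCBr | starting material
3 | pent-4-en-1-ylmagnesium bromide | C=CCCC[Mg]Br | intermediate (not isolated)
4 | 11-bromoundec-1-ene | C=CCCCCCCCCCBr | intermediate
5 | hex-1-yne | CCCCC#C | starting material
6 | chloro[(E)-hex-1-en-1-yl]zirconocene (Cp rings drawn σ‑bonded) | CCCC/C=C/[Zr](Cl)(C1C=CC=C1)C1C=CC=C1 | intermediate (not isolated)
7 | (E)-1-iodohex-1-ene | CCCC/C=C/I | intermediate
8 | 9-(11-bromoundecyl)-9-borabicyclo[3.3.1]nonane | BrCCCCCCCCCCCB1C2CCCC1CCC2 | intermediate (not isolated)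
9 | (5E)-17-bromoheptadec-5-ene | CCCC/C=C/CCCCCCCCCCCBr | intermediate
10 | [(13E)-1-diazooctadec-13-en-1-yl]trimethylsilane | CCCC/C=C/CCCCCCCCCCCC(=[N+]=[N-])[Si](C)(C)C | intermediate
11 | (4R)-4-(tert-butyldimethylsilyloxy)cyclopent-2-en-1-one | O=C1C=C[C@H](O[Si](C)(C)C(C)(C)C)C1 | starting material
12 | (3R,4R)-4-(tert-butyldimethylsilyloxy)-3-(4,4,5,5-tetramethyl-1,3,2-dioxaborolan-2-yl)cyclopentan-1-one (B trans to OTBS) | O=C1C[C@@H](B2OC(C)(C)C(C)(C)O2)[C@H](O[Si](C)(C)C(C)(C)C)C1 | intermediate (not isolated)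
13 | (3R,4R)-4-(tert-butyldimethylsilyloxy)-3-hydroxycyclopentan-1-one (trans) | O=C1C[C@@H](O)[C@H](O[Si](C)(C)C(C)(C)C)C1 | intermediate
14 | (3R,4R)-3,4-bis(tert-butyldimethylsilyloxy)cyclopentan-1-one (trans, C2‑symmetric) | O=C1C[C@@H](O[Si](C)(C)C(C)(C)C)[C@H](O[Si](C)(C)C(C)(C)C)C1 | intermediate
15 | (4R,5R)-4,5-bis(tert-butyldimethylsilyloxy)-2-[(12E)-heptadec-12-en-1-yl]-2-(trimethylsilyl)cyclohexan-1-one (both C‑2 epimers) | CCCC/C=C/CCCCCCCCCCCC1([Si](C)(C)C)C(=O)C[C@@H](O[Si](C)(C)C(C)(C)C)[C@H](O[Si](C)(C)C(C)(C)C)C1 | intermediate (not isolated)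
16 | {[(4R,5R)-4,5-bis(tert-butyldimethylsilyloxy)-2-[(12E)-heptadec-12-en-1-yl]cyclohex-1-en-1-yl]oxy}trimethylsilane | CCCC/C=C/CCCCCCCCCCCC1=C(O[Si](C)(C)C)C[C@@H](O[Si](C)(C)C(C)(C)C)[C@H](O[Si](C)(C)C(C)(C)C)C1 | intermediate (not isolated)
17 | (2R,4R,5R)-4,5-bis(tert-butyldimethylsilyloxy)-2-[(12E)-heptadec-12-en-1-yl]-2-(trimethylsilyloxy)cyclohexan-1-one (OTMS trans to the OTBS 1,3 to it) | CCCC/C=C/CCCCCCCCCCC[C@]1(O[Si](C)(C)C)C(=O)C[C@@H](O[Si](C)(C)C(C)(C)C)[C@H](O[Si](C)(C)C(C)(C)C)C1 | intermediate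
18 | (3R,4R,6R)-3,4-bis(tert-butyldimethylsilyloxy)-6-[(12E)-heptadec-12-en-1-yl]-6-(trimethylsilyloxy)cyclohex-1-en-1-yl trifluoromethanesulfonate | CCCC/C=C/CCCCCCCCCCC[C@]1(O[Si](C)(C)C)C(OS(=O)(=O)C(F)(F)F)=C[C@@H](O[Si](C)(C)C(C)(C)C)[C@H](O[Si](C)(C)C(C)(C)C)C1 | intermediate
19 | (3R,4R,6R)-3,4-bis(tert-butyldimethylsilyloxy)-6-[(12E)-heptadec-12-en-1-yl]-6-(trimethylsilyloxy)cyclohex-1-ene | CCCC/C=C/CCCCCCCCCCC[C@]1(O[Si](C)(C)C)C=C[C@@H](O[Si](C)(C)C(C)(C)C)[C@H](O[Si](C)(C)C(C)(C)C)C1 | intermediate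
20 | (1R,4R,5R)-1-[(12E)-heptadec-12-en-1-yl]cyclohex-2-ene-1,4,5-triol (4‑OH/5‑OH trans, 1‑OH cis to 4‑OH) | CCCC/C=C/CCCCCCCCCCC[C@]1(O)C=C[C@@H](O)[C@H](O)C1 | target

**Step count and risks**
Total step count: 10. Longest linear sequence: 7 steps (1, 3, 4, 7, 8, 9, 10).

Most likely to fail:

Step 7 (the proposed new step). The hindered disubstituted diazoalkane may insert slowly, the silyl shift may stall, or the facial selectivity of the oxidation may be modest, since it rests on oxygen transfer leading at C1. Fallback with known reactions only: setting out from 14, Sc(OTf)3‑catalysed homologation with commercial TMSCHN2 gives the unsubstituted enol silane {[(4R,5R)-4,5-bis(tert-butyldimethylsilyloxy)cyclohex-1-en-1-yl]oxy}trimethylsilane F1. MeLi (THF, 0 °C) cleaves it to the regiodefined lithium (4R,5R)-4,5-bis(tert-butyldimethylsilyloxy)cyclohex-1-en-1-olate F2, which is alkylated with bromide 9 (NaI, DMPU) to (4R,5R)-4,5-bis(tert-butyldimethylsilyloxy)-2-[(12E)-heptadec-12-en-1-yl]cyclohexan-1-one F3. Thermodynamic silylation (TMSCl, NaI, Et3N, MeCN) gives enol silane 16, now isolated, and a separate Rubottom oxidation (mCPBA, NaHCO3) comes back to the route at 17. Step 4 and compound 10 are then not needed.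

Step 5. Ketone 13 carries two β‑leaving groups and the copper alkoxide medium can trigger elimination. Fallback setting out from 11: nucleophilic epoxidation (30% H2O2, cat. NaOH, MeOH, −20 °C) anti to the silyloxy group gives (1S,4R,5R)-4-(tert-butyldimethylsilyloxy)-6-oxabicyclo[3.1.0]hexan-2-one F4. Reductive opening of its Cα–O bond with sodium phenylselenide [(PhSe)2, NaBH4, AcOH, EtOH] comes back to the route at 13.

Step 8. The enolate of 17 has a β‑silyloxy group that can be expelled and an α′‑OTMS group that can migrate to the enolate oxygen. Fallback setting out from 17, with no enolate and no palladium: DIBAL‑H (CH2Cl2, −78 °C) gives (2R,4R,5R)-4,5-bis(tert-butyldimethylsilyloxy)-2-[(12E)-heptadec-12-en-1-yl]-2-(trimethylsilyloxy)cyclohexan-1-ol F5 (either C‑1 epimer). Syn‑dehydration with Burgess reagent (toluene, 70 °C) can take a hydrogen only from the CH2 side and comes back to the route at 19, replacing steps 8 and 9.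

**Further compounds**
F1 | step 7 | {[(4R,5R)-4,5-bis(tert-butyldimethylsilyloxy)cyclohex-1-en-1-yl]oxy}trimethylsilane | C1=C(O[Si](C)(C)C)C[C@@H](O[Si](C)(C)C(C)(C)C)[C@H](O[Si](C)(C)C(C)(C)C)C1
F2 | step 7 | lithium (4R,5R)-4,5-bis(tert-butyldimethylsilyloxy)cyclohex-1-en-1-olate | C1=C(O[Li])C[C@@H](O[Si](C)(C)C(C)(C)C)[C@H](O[Si](C)(C)C(C)(C)C)C1
F3 | step 7 | (4R,5R)-4,5-bis(tert-butyldimethylsilyloxy)-2-[(12E)-heptadec-12-en-1-yl]cyclohexan-1-one (C‑2 epimers) | CCCC/C=C/CCCCCCCCCCCC1C(=O)C[C@@H](O[Si](C)(C)C(C)(C)C)[C@H](O[Si](C)(C)C(C)(C)C)C1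
F4 | step 5 | (1S,4R,5R)-4-(tert-butyldimethylsilyloxy)-6-oxabicyclo[3.1.0]hexan-2-one | O=C1[C@H]2O[C@H]2[C@H](O[Si](C)(C)C(C)(C)C)C1
F5 | step 8 | (2R,4R,5R)-4,5-bis(tert-butyldimethylsilyloxy)-2-[(12E)-heptadec-12-en-1-yl]-2-(trimethylsilyloxy)cyclohexan-1-ol (C‑1 epimers) | CCCC/C=C/CCCCCCCCCCC[C@]1(O[Si](C)(C)C)C(O)C[C@@H](O[Si](C)(C)C(C)(C)C)[C@H](O[Si](C)(C)C(C)(C)C)C1
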